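**Retrosynthetic overview**
1. Ring A of the flavone carries four contiguous O-bearing carbons, C5(OH)–C6(OMe)–C7(OMe)–C8(OMe), with the C6/C7 dimethoxy pair in the middle. This is the carbon/oxygen pattern of the four-membered ring of dimethyl squarate.
2. Ring A is cut at C4a–C5 and at C8–C8a. C5–C8 become the four squarate carbons, and C4a=C8a becomes the C5=C6 double bond of a preformed 2-aryl-4-pyranone that already holds rings C and B.
3. Forward: the C6-lithiated pyranone adds to squarate (C8–C8a bond) and the alkoxide is methylated, which gives the future 8-OMe. A thermal 4π-opening/6π-closure then expands the four-membered ring to ring A (C4a–C5 bond).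
4. The key step is an isomerisation (C19H18O7 to C19H18O7) that gives the target directly, because the ketene oxygen emerges as the free 5-OH.
5. Ring order: B (bought), C (step 1), A (step 3).

Key step: step 3

Remark on the chemistry: the target has no stereocentre and is achiral, so no enantiocontrol is needed. Compounds 7, 8 and 10 each carry one transient stereocentre, are racemic, and lose that centre on aromatisation.

**Step 1**
Reactants: 1 (E)-4-methoxybut-3-en-2-one; 2 4-methoxybenzoyl chloride
Product: 4 2-(4-methoxyphenyl)-4H-pyran-4-one, via methoxyenone diketone 3 (not isolated)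
Conditions: 1 (2 equiv), LiHMDS (2 equiv), THF, −78 °C; then 2; aq. NH4Cl; crude 3, TFA (cat.), toluene, rt
Reagents that add atoms: none
Why: Claisen-type C-acylation of the kinetic lithium enolate of the vinylogous ester gives β-diketone 3, whose enol oxygen adds 6-endo to the β-methoxyenone and expels methanol under acid catalysis (addition–elimination cyclocondensation to a γ-pyrone).

**Step 2**
Reactants: 4 2-(4-methoxyphenyl)-4H-pyran-4-one; 5 dimethyl squarate (3,4-dimethoxycyclobut-3-ene-1,2-dione)
Product: 8 (±)-2,3,4-trimethoxy-4-[6-(4-methoxyphenyl)-4-oxo-4H-pyran-2-yl]cyclobut-2-en-1-one, via lithiopyranone 6 (not isolated), via lithium alkoxide 7 (not isolated)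
Conditions: TMPH, n-BuLi, THF, 0 °C; 4, −78 °C; 5, −78 °C; MeOTf (1.1 equiv), −78 to 0 °C; pH 7 buffer
Reagents that add atoms: methyl trifluoromethanesulfonate, COS(=O)(=O)C(F)(F)F
Why: Deprotonative lithiation at C6–H, alpha to the ring oxygen (the site at which chromones and β-alkoxyacrylates are lithiated by hindered lithium amides), gives a vinyllithium that adds 1,2 to one of the two equivalent squarate carbonyls at −78 °C, and the charged tertiary alkoxide should be methylated by MeOTf faster than the neutral pyranone carbonyl (organolithium 1,2-addition to a squarate ester with in situ O-alkylation); the new quaternary centre is racemic and is erased in step 3.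

**Step 3**
Reactants: 8 (±)-2,3,4-trimethoxy-4-[6-(4-methoxyphenyl)-4-oxo-4H-pyran-2-yl]cyclobut-2-en-1-one
Product: 11 gardenin B (5-hydroxy-6,7,8,4'-tetramethoxyflavone), via dienylketene 9 (not isolated), via cyclohexadienone 10 (not isolated)
Conditions: toluene (degassed, 0.01 M), 110 °C, Ar
Reagents that add atoms: none
Why: Heating breaks the C1–C4 σ-bond of the cyclobutenone in a 4π conrotatory electrocyclic opening in which the C4 methoxy donor rotates outward, so that the pyranonyl group of dienylketene 9 lies cis to the ketene. The triene made of the ketene C5=C6, the C7=C8 double bond and the pyranone C8a=C4a double bond (flavone numbering) then closes by a 6π disrotatory electrocyclisation, which forms the C4a–C5 bond and closes ring A as a six-membered carbocycle (10), whose C4a–H lies between two carbonyl groups and should enolise at once to the phenol. The closest known reaction type is the Moore–Liebeskind ring expansion of squarate-derived 4-alkenyl- and 4-heteroaryl-4-alkoxycyclobutenones (2-furyl, dihydropyran-6-yl) to mono-protected hydroquinones. No stereocentre is created in 11, and the centres of 8 and 10 vanish on aromatisation. Regioselectivity is secured because C4a–H is the only pyranone position next to the point of attachment, and it is the nucleophilic α-carbon of a vinylogous ester facing the electrophilic ketene carbon. The oxygen pattern needs no later correction, since C8–O was methylated in step 2, the ketene oxygen appears as the free 5-OH whose hydrogen bond to C4=O keeps it from adding to unreacted ketene, and high dilution suppresses ketene dimerisation.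

**Compound list**
1 | (E)-4-methoxybut-3-en-2-one | CO/C=C/C(C)=O | starting material
2 | 4-methoxybenzoyl chloride | COc1ccc(cc1)C(Cl)=O | starting material
3 | (E)-5-methoxy-1-(4-methoxyphenyl)pent-4-ene-1,3-dione | CO/C=C/C(=O)CC(=O)c1ccc(OC)cc1 | intermediate
4 | 2-(4-methoxyphenyl)-4H-pyran-4-one | COc1ccc(cc1)-c1cc(=O)cco1 | intermediate
5 | dimethyl squarate | COC1=C(OC)C(=O)C1=O | starting material
6 | 6-lithio-2-(4-methoxyphenyl)-4H-pyran-4-one | [Li]c1cc(=O)cc(o1)-c1ccc(OC)cc1 | intermediate
7 | lithium alkoxide of the 1,2-adduct (racemic) | [Li]OC1(C(OC)=C(OC)C1=O)c1cc(=O)cc(o1)-c1ccc(OC)cc1 | intermediate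
8 | (±)-2,3,4-trimethoxy-4-[6-(4-methoxyphenyl)-4-oxo-4H-pyran-2-yl]cyclobut-2-en-1-one | COC1=C(OC)C(OC)(C1=O)c1cc(=O)cc(o1)-c1ccc(OC)cc1 | intermediate
9 | (Z)-2,3,4-trimethoxy-4-[6-(4-methoxyphenyl)-4-oxo-4H-pyran-2-yl]buta-1,3-dien-1-one (dienylketene) | COC(=C=O)/C(OC)=C(/OC)c1cc(=O)cc(o1)-c1ccc(OC)cc1 | intermediate
10 | (±)-6,7,8-trimethoxy-2-(4-methoxyphenyl)-4aH-chromene-4,5-dione | COC1=C(OC)C(=O)C2C(=O)C=C(OC2=C1OC)c1ccc(OC)cc1 | intermediate
11 | gardenin B, 5-hydroxy-6,7,8-trimethoxy-2-(4-methoxyphenyl)-4H-chromen-4-one | COc1ccc(-c2cc(=O)c3c(O)c(OC)c(OC)c(OC)c3o2)cc1 | target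

**Total step count:** 3. **Longest linear sequence:** 3 (1 or 2 → 4 → 8 → 11).

**Steps most likely to fail**

Step 2. The lithiated pyranone may condense with unreacted 4. Lithiation may instead occur at C3 or C5, with ring opening. MeOTf may also alkylate the pyranone carbonyl oxygen in competition with the hindered alkoxide.

The fallback sets out from 4 and comes back at 8. It replaces the deprotonation and in situ trap by an isolable halide, a milder magnesium nucleophile and a neutral methylation.
- C6–H zincation of 4 with a TMP–zinc amide base at room temperature (the kind of metalation known for C2 of chromones), followed by iodolysis, should give 2-iodo-6-(4-methoxyphenyl)-4H-pyran-4-one F1.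
- Iodine–magnesium exchange with i-PrMgCl·LiCl at −40 °C, addition to 5 and a proton quench should give (±)-4-hydroxy-2,3-dimethoxy-4-[6-(4-methoxyphenyl)-4-oxo-4H-pyran-2-yl]cyclobut-2-en-1-one F2.
- O-methylation of F2 with MeI/Ag2O in MeCN at rt, conditions that leave the pyranone carbonyl alone, gives 8.

Step 3. After ring opening, the ketene may be consumed by dimerisation or by adventitious nucleophiles faster than it closes onto the partly delocalised pyranone double bond.

The fallback sets out from 5 and comes back at 11. It builds ring A first on a simple vinyl ether, the best-precedented substrate type, and ring C afterwards.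
- 1-Methoxyvinyllithium (methyl vinyl ether, t-BuLi) adds to 5, and a MeOTf trap gives (±)-2,3,4-trimethoxy-4-(1-methoxyvinyl)cyclobut-2-en-1-one F3.
- Thermolysis of F3 in toluene should give 2,3,4,5-tetramethoxyphenol F4.
- NIS iodination at the only free ring position gives 2-iodo-3,4,5,6-tetramethoxyphenol F5.
- Pd-catalysed three-component carbonylative Sonogashira coupling and cyclisation of F5 with CO and 4-ethynylanisole in Et2NH gives tangeretin F6.
- Chelation-controlled 5-O-demethylation of F6 with BCl3 in CH2Cl2 gives 11.

Step 1. O-acylation or double acylation of the enolate, or base-induced oligomerisation of the methoxyenone, may erode the supply of 3.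

The fallback sets out from 1 and comes back at 4. It forms ring C by cycloaddition instead of acylation.
- Silylation of 1 (TMSCl, Et3N, ZnCl2) gives Danishefsky's diene, (E)-1-methoxy-3-(trimethylsilyloxy)buta-1,3-diene F7.
- Lewis-acid-promoted hetero-Diels–Alder reaction of F7 with 4-methoxybenzaldehyde and acid work-up gives (±)-2-(4-methoxyphenyl)-2,3-dihydro-4H-pyran-4-one F8.
- Dehydrogenation of F8 with DDQ in dioxane, in the manner of a flavanone-to-flavone oxidation, gives 4.

**Further compounds**
F1 | step 2 | 2-iodo-6-(4-methoxyphenyl)-4H-pyran-4-one | O=c1cc(I)oc(-c2ccc(OC)cc2)c1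
F2 | step 2 | (±)-4-hydroxy-2,3-dimethoxy-4-[6-(4-methoxyphenyl)-4-oxo-4H-pyran-2-yl]cyclobut-2-en-1-one | COC1=C(OC)C(O)(C1=O)c1cc(=O)cc(o1)-c1ccc(OC)cc1
F3 | step 3 | (±)-2,3,4-trimethoxy-4-(1-methoxyvinyl)cyclobut-2-en-1-one | COC(=C)C1(OC)C(OC)=C(OC)C1=O
F4 | step 3 | 2,3,4,5-tetramethoxyphenol | COc1cc(O)c(OC)c(OC)c1OC
F5 | step 3 | 2-iodo-3,4,5,6-tetramethoxyphenol | COc1c(I)c(O)c(OC)c(OC)c1OC
F6 | step 3 | tangeretin (5,6,7,8,4'-pentamethoxyflavone) | COc1ccc(cc1)-c1cc(=O)c2c(OC)c(OC)c(OC)c(OC)c2o1
F7 | step 1 | (E)-1-methoxy-3-(trimethylsilyloxy)buta-1,3-diene | CO/C=C/C(=C)O[Si](C)(C)C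
F8 | step 1 | (±)-2-(4-methoxyphenyl)-2,3-dihydro-4H-pyran-4-one | COc1ccc(cc1)C1CC(=O)C=CO1
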